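**Retrosynthetic overview**
- Target ⇐ desilylation ⇐ 5,12-diketone ⇐ double Dess–Martin oxidation of a 5,12-diol, so both carbonyls are unmasked only at the end.
- C5–C6: Nozaki–Hiyama–Kishi coupling of an (E)-alkenyl iodide (C6–C16 half) with a β,γ-unsaturated aldehyde (aryl–C1–C5 half).
- C12–C13: hydrozirconation/zinc transmetalation of silylated 2-methylbut-3-yn-2-ol and addition to an (R)-α-methyl aldehyde; C6=C7 by zirconium-catalysed carboalumination–iodination of a terminal alkyne.
- C11: lipase-catalysed desymmetrisation of 2-methylpropane-1,3-diol; C9–C10 by copper-catalysed Grignard/tosylate coupling.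
- Aryl–C1: copper-catalysed aryl Grignard/allylic bromide coupling; no ring is formed in the route, the benzene ring is bought as 4-hydroxy-3-methylbenzaldehyde.

Assumption: the Pseudomonas fluorescens lipase is taken to give the (S)-monoacetate of 2-methylpropane-1,3-diol (the sense reported for this diol, recalled rather than re-checked); chain locants C1–C16 are those of the hexadecatriene chain (C1 = benzylic carbon), and carbinol centres that are later oxidised are carried as epimer mixtures.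

**Route**

Step 1
Reactants: 1 2-methylpropane-1,3-diol
Product: 2 (S)-3-hydroxy-2-methylpropyl acetate
Conditions: lipase from Pseudomonas fluorescens (immobilised), vinyl acetate (3 equiv), CHCl3, 30 °C; stopped at ca. 25% diacetate; product used promptly
Reagents that add atoms: vinyl acetate, C=COC(C)=O
Why: Enzymatic desymmetrisation (irreversible transesterification) by a lipase, a serine hydrolase, which acylates only the pro-S hydroxymethyl arm of the prochiral diol and so sets the stereocentre as (S); slower over-acylation of the minor (R)-monoester to achiral diacetate lifts the ee to about 98%.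

Step 2
Reactants: 2 (S)-3-hydroxy-2-methylpropyl acetate
Product: 3 (R)-3-[(tert-butyldiphenylsilyl)oxy]-2-methylpropyl acetate
Conditions: TBDPSCl, imidazole, CH2Cl2, 0 °C
Reagents that add atoms: tert-butyl(chloro)diphenylsilane, CC(C)(C)[Si](Cl)(c1ccccc1)c1ccccc1
Why: Fast silylation of the primary alcohol locks the two arms before acetyl migration can racemise the monoester; the descriptor changes only through CIP priorities.

Step 3
Reactants: 3 (R)-3-[(tert-butyldiphenylsilyl)oxy]-2-methylpropyl acetate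
Product: 4 (R)-3-[(tert-butyldiphenylsilyl)oxy]-2-methylpropan-1-ol
Conditions: K2CO3 (0.2 equiv), MeOH, 0 °C
Reagents that add atoms: none
Why: Zemplén-type base-catalysed transesterification removes the acetate, and the bulky TBDPS group does not migrate at 0 °C, so the stereocentre is not scrambled.

Step 4
Reactants: 4 (R)-3-[(tert-butyldiphenylsilyl)oxy]-2-methylpropan-1-ol
Product: 5 (S)-3-[(tert-butyldiphenylsilyl)oxy]-2-methylpropyl 4-methylbenzenesulfonate
Conditions: TsCl, Et3N, DMAP (cat.), CH2Cl2, 0 °C → rt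
Reagents that add atoms: 4-methylbenzenesulfonyl chloride, Cc1ccc(cc1)S(Cl)(=O)=O
Why: Sulfonylation of the primary alcohol gives the leaving group for chain extension without touching the stereocentre.

Step 5
Reactants: 5 (S)-3-[(tert-butyldiphenylsilyl)oxy]-2-methylpropyl 4-methylbenzenesulfonate; 6 (4-bromobut-1-yn-1-yl)trimethylsilane
Product: 8 (R)-tert-butyl{[2-methyl-7-(trimethylsilyl)hept-6-yn-1-yl]oxy}diphenylsilane, via Grignard reagent 7 (not isolated)
Conditions: 6 (2 equiv), Mg, THF, rt → 40 °C; then 5, Li2CuCl4 (5 mol%), THF, −78 °C → rt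
Reagents that add atoms: none
Why: Kochi–Schlosser copper-catalysed sp3–sp3 coupling of a primary tosylate with a Grignard reagent; the stereocentre is β to the reacting carbon and untouched.

Step 6
Reactants: 8 (R)-tert-butyl{[2-methyl-7-(trimethylsilyl)hept-6-yn-1-yl]oxy}diphenylsilane
Product: 9 (R)-2-methylhept-6-yn-1-ol
Conditions: TBAF (2.5 equiv), THF, 0 °C → rt
Reagents that add atoms: none
Why: Fluoride-induced desilylation cleaves the O–Si bond and the alkynyl C–Si bond in one operation.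

Step 7
Reactants: 9 (R)-2-methylhept-6-yn-1-ol
Product: 11 (R,E)-7-iodo-2,6-dimethylhept-6-en-1-ol, via alkenylalane 10 (not isolated)
Conditions: Me3Al (3 equiv), Cp2ZrCl2 (0.25 equiv), CH2Cl2, 0 °C → rt; then I2, THF, −30 → 0 °C
Reagents that add atoms: trimethylaluminium, C[Al](C)C; iodine, II
Why: Negishi zirconium-catalysed carboalumination adds methyl and aluminium syn across the terminal alkyne (aluminium terminal), and iodinolysis with retention gives the (E)-iodoalkene; the hydroxyl is carried as its aluminium alkoxide.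

Step 8
Reactants: 11 (R,E)-7-iodo-2,6-dimethylhept-6-en-1-ol
Product: 12 (R,E)-7-iodo-2,6-dimethylhept-6-enal
Conditions: DMP (1.3 equiv), NaHCO3, CH2Cl2, 0 °C → rt; used crude at once
Reagents that add atoms: none
Why: Buffered Dess–Martin oxidation gives the α-methyl aldehyde under non-basic conditions, so the stereocentre is not epimerised.

Step 9
Reactants: 13 2-methylbut-3-yn-2-ol
Product: 14 triethyl[(2-methylbut-3-yn-2-yl)oxy]silane
Conditions: TESOTf, 2,6-lutidine, CH2Cl2, 0 °C
Reagents that add atoms: triethylsilyl trifluoromethanesulfonate, CC[Si](CC)(CC)OS(=O)(=O)C(F)(F)F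
Why: Silylation of the hindered tertiary alcohol with the reactive silyl triflate.

Step 10
Reactants: 12 (R,E)-7-iodo-2,6-dimethylhept-6-enal; 14 triethyl[(2-methylbut-3-yn-2-yl)oxy]silane
Product: 17 (3E,5RS,6R,10E)-11-iodo-2,6,10-trimethyl-2-[(triethylsilyl)oxy]undeca-3,10-dien-5-ol, via alkenylzirconocene 15 (not isolated), via alkenylzinc 16 (not isolated)
Conditions: 14 (1.6 equiv), Cp2Zr(H)Cl (1.6 equiv), CH2Cl2, rt; Me2Zn (1.6 equiv, toluene), −65 °C; then 12, 0 °C
Reagents that add atoms: none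
Why: Wipf hydrozirconation–zinc transmetalation–carbonyl addition, in which syn hydrozirconation fixes the (E)-alkene and the alkenylzinc adds 1,2 to the aldehyde without touching the iodoalkene or enolising the α-centre; the new carbinol forms as an epimer mixture that is erased by later oxidation.

Step 11
Reactants: 18 4-hydroxy-3-methylbenzaldehyde
Product: 19 3-bromo-4-hydroxy-5-methylbenzaldehyde
Conditions: Br2 (1.05 equiv), AcOH, rt
Reagents that add atoms: bromine, BrBr
Why: Electrophilic aromatic bromination directed by the phenol to its only free ortho position (para is blocked by the formyl group).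

Step 12
Reactants: 19 3-bromo-4-hydroxy-5-methylbenzaldehyde
Product: 20 3-bromo-4-methoxy-5-methylbenzaldehyde
Conditions: MeI, K2CO3, DMF, rt → 40 °C
Reagents that add atoms: iodomethane, CI
Why: Williamson O-methylation of the acidic, formyl-activated phenoxide.

Step 13
Reactants: 20 3-bromo-4-methoxy-5-methylbenzaldehyde
Product: 22 3-bromo-4-methoxy-5-methylphenol, via aryl formate 21 (not isolated)
Conditions: mCPBA (1.5 equiv), CH2Cl2, rt; then MeOH, K2CO3 (cat.), rt
Reagents that add atoms: 3-chloroperoxybenzoic acid, OOC(=O)c1cccc(Cl)c1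
Why: Baeyer–Villiger (Dakin-type) oxidation with migration of the para-methoxy aryl group gives the aryl formate, which is methanolysed to the phenol.

Step 14
Reactants: 22 3-bromo-4-methoxy-5-methylphenol
Product: 23 (3-bromo-4-methoxy-5-methylphenoxy)triisopropylsilane
Conditions: TIPSCl, imidazole, DMF, rt
Reagents that add atoms: chlorotriisopropylsilane, CC(C)[Si](Cl)(C(C)C)C(C)C
Why: Silylation of the unhindered phenol; the triisopropylsilyl ether withstands Grignard formation, acid methanolysis and the oxidations ahead.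

Step 15
Reactants: 24 but-3-yn-1-ol
Product: 25 (but-3-yn-1-yloxy)(tert-butyl)dimethylsilane
Conditions: TBSCl, imidazole, CH2Cl2, 0 °C → rt
Reagents that add atoms: tert-butyl(chloro)dimethylsilane, CC(C)(C)[Si](C)(C)Cl
Why: Standard silylation of the primary alcohol.

Step 16
Reactants: 25 (but-3-yn-1-yloxy)(tert-butyl)dimethylsilane
Product: 28 (E)-5-[(tert-butyldimethylsilyl)oxy]-3-methylpent-2-en-1-ol, via alkenylalane 26 (not isolated), via lithium alanate 27 (not isolated)
Conditions: Me3Al (2.5 equiv), Cp2ZrCl2 (0.25 equiv), CH2Cl2, 0 °C → rt; evaporate; n-BuLi, THF–hexane, −78 → 0 °C; (CH2O)n, rt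
Reagents that add atoms: trimethylaluminium, C[Al](C)C; paraformaldehyde (formaldehyde unit), C=O
Why: Negishi carboalumination (syn, aluminium terminal) followed by hydroxymethylation of the derived alanate with retention gives the (E)-trisubstituted allylic alcohol.

Step 17
Reactants: 28 (E)-5-[(tert-butyldimethylsilyl)oxy]-3-methylpent-2-en-1-ol
Product: 29 [(E)-(5-bromo-3-methylpent-3-en-1-yl)oxy](tert-butyl)dimethylsilane
Conditions: CBr4, PPh3, CH2Cl2, −20 → 0 °C; used at once
Reagents that add atoms: carbon tetrabromide, BrC(Br)(Br)Br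
Why: Appel bromination proceeds by SN2 at the primary allylic carbon without allylic transposition or loss of E geometry.

Step 18
Reactants: 23 (3-bromo-4-methoxy-5-methylphenoxy)triisopropylsilane; 29 [(E)-(5-bromo-3-methylpent-3-en-1-yl)oxy](tert-butyl)dimethylsilane
Product: 31 tert-butyl{[(E)-5-{2-methoxy-3-methyl-5-[(triisopropylsilyl)oxy]phenyl}-3-methylpent-3-en-1-yl]oxy}dimethylsilane, via aryl Grignard 30 (not isolated)
Conditions: 23 (1.3 equiv), Mg, THF, 50 °C; then Li2CuCl4 (3 mol%), 29, THF, −20 → 0 °C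
Reagents that add atoms: none
Why: Copper-catalysed Kochi-type coupling of the aryl Grignard with the primary allylic bromide; attack at the unhindered α-carbon (the γ-carbon is fully substituted) keeps the E geometry.

Step 19
Reactants: 31 tert-butyl{[(E)-5-{2-methoxy-3-methyl-5-[(triisopropylsilyl)oxy]phenyl}-3-methylpent-3-en-1-yl]oxy}dimethylsilane
Product: 32 (E)-5-{2-methoxy-3-methyl-5-[(triisopropylsilyl)oxy]phenyl}-3-methylpent-3-en-1-ol
Conditions: CSA (0.1 equiv), MeOH–CH2Cl2 (1:1), 0 °C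
Reagents that add atoms: none
Why: Acid-catalysed methanolysis removes the primary alkyl silyl ether far faster than the bulky aryl triisopropylsilyl ether.

Step 20
Reactants: 32 (E)-5-{2-methoxy-3-methyl-5-[(triisopropylsilyl)oxy]phenyl}-3-methylpent-3-en-1-ol
Product: 33 (E)-5-{2-methoxy-3-methyl-5-[(triisopropylsilyl)oxy]phenyl}-3-methylpent-3-enal
Conditions: DMP (1.2 equiv), NaHCO3, CH2Cl2, 0 °C, 45 min; crude aldehyde used at once
Reagents that add atoms: none
Why: Buffered Dess–Martin oxidation forms the β,γ-unsaturated aldehyde without base, so the alkene does not move into conjugation.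

Step 21
Reactants: 33 (E)-5-{2-methoxy-3-methyl-5-[(triisopropylsilyl)oxy]phenyl}-3-methylpent-3-enal; 17 (3E,5RS,6R,10E)-11-iodo-2,6,10-trimethyl-2-[(triethylsilyl)oxy]undeca-3,10-dien-5-ol
Product: 35 (2E,5RS,6E,11R,12RS,13E)-1-{2-methoxy-3-methyl-5-[(triisopropylsilyl)oxy]phenyl}-3,7,11,15-tetramethyl-15-[(triethylsilyl)oxy]hexadeca-2,6,13-triene-5,12-diol, via alkenylchromium 34 (not isolated)
Conditions: 33 (1.5 equiv), CrCl2 (8 equiv), NiCl2 (2 mol%), degassed DMSO, rt, 16 h
Reagents that add atoms: none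
Why: Nozaki–Hiyama–Kishi coupling, in which zerovalent nickel inserts into the C–I bond with retention and the alkenyl group passes to trivalent chromium, which adds 1,2 to the aldehyde under non-basic conditions that tolerate the free hydroxyl and do not isomerise the β,γ-unsaturated aldehyde; the new carbinol is an epimer mixture that is oxidised next.

Step 22
Reactants: 35 (2E,5RS,6E,11R,12RS,13E)-1-{2-methoxy-3-methyl-5-[(triisopropylsilyl)oxy]phenyl}-3,7,11,15-tetramethyl-15-[(triethylsilyl)oxy]hexadeca-2,6,13-triene-5,12-diol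
Product: 36 (2E,6E,11R,13E)-1-{2-methoxy-3-methyl-5-[(triisopropylsilyl)oxy]phenyl}-3,7,11,15-tetramethyl-15-[(triethylsilyl)oxy]hexadeca-2,6,13-triene-5,12-dione
Conditions: DMP (3 equiv), NaHCO3 (10 equiv), CH2Cl2, 0 °C → rt
Reagents that add atoms: none
Why: Double Dess–Martin oxidation converts both allylic carbinols (all four diastereomers) into one diketone under buffered conditions that neither epimerise C11 nor conjugate the C2 alkene.

Step 23
Reactants: 36 (2E,6E,11R,13E)-1-{2-methoxy-3-methyl-5-[(triisopropylsilyl)oxy]phenyl}-3,7,11,15-tetramethyl-15-[(triethylsilyl)oxy]hexadeca-2,6,13-triene-5,12-dione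
Product: 37 (2E,6E,11R,13E)-15-hydroxy-1-(5-hydroxy-2-methoxy-3-methylphenyl)-3,7,11,15-tetramethylhexadeca-2,6,13-triene-5,12-dione
Conditions: TBAF (4 equiv), AcOH (4 equiv), THF, 0 °C → rt
Reagents that add atoms: none
Why: Acetic acid-buffered fluoride desilylation removes the aryl and the tertiary silyl ethers near neutrality, sparing the α-methyl ketone and the skipped enone.

**Compound list**

1 | 2-methylpropane-1,3-diol | CC(CO)CO | starting material
2 | (S)-3-hydroxy-2-methylpropyl acetate | CC(=O)OC[C@@H](C)CO | intermediate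
3 | (R)-3-[(tert-butyldiphenylsilyl)oxy]-2-methylpropyl acetate | CC(=O)OC[C@@H](C)CO[Si](c1ccccc1)(c1ccccc1)C(C)(C)C | intermediate
4 | (R)-3-[(tert-butyldiphenylsilyl)oxy]-2-methylpropan-1-ol | OC[C@@H](C)CO[Si](c1ccccc1)(c1ccccc1)C(C)(C)C | intermediate
5 | (S)-3-[(tert-butyldiphenylsilyl)oxy]-2-methylpropyl 4-methylbenzenesulfonate | Cc1ccc(cc1)S(=O)(=O)OC[C@@H](C)CO[Si](c1ccccc1)(c1ccccc1)C(C)(C)C | intermediate
6 | (4-bromobut-1-yn-1-yl)trimethylsilane | C[Si](C)(C)C#CCCBr | starting material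
7 | [4-(trimethylsilyl)but-3-yn-1-yl]magnesium bromide | C[Si](C)(C)C#CCC[Mg]Br | intermediate
8 | (R)-tert-butyl{[2-methyl-7-(trimethylsilyl)hept-6-yn-1-yl]oxy}diphenylsilane | C[Si](C)(C)C#CCCC[C@@H](C)CO[Si](c1ccccc1)(c1ccccc1)C(C)(C)C | intermediate
9 | (R)-2-methylhept-6-yn-1-ol | C#CCCC[C@@H](C)CO | intermediate
10 | [(R,E)-7-(dimethylalumanyloxy)-2,6-dimethylhept-1-en-1-yl]dimethylalumane | C[Al](C)/C=C(\C)CCC[C@@H](C)CO[Al](C)C | intermediate
11 | (R,E)-7-iodo-2,6-dimethylhept-6-en-1-ol | I/C=C(\C)CCC[C@@H](C)CO | intermediate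
12 | (R,E)-7-iodo-2,6-dimethylhept-6-enal | I/C=C(\C)CCC[C@@H](C)C=O | intermediate
13 | 2-methylbut-3-yn-2-ol | CC(C)(O)C#C | starting material
14 | triethyl[(2-methylbut-3-yn-2-yl)oxy]silane | CC[Si](CC)(CC)OC(C)(C)C#C | intermediate
15 | chlorobis(cyclopentadienyl)[(E)-3-methyl-3-(triethylsilyloxy)but-1-en-1-yl]zirconium | CC[Si](CC)(CC)OC(C)(C)/C=C/[Zr](Cl)(C1C=CC=C1)C1C=CC=C1 | intermediate
16 | methyl[(E)-3-methyl-3-(triethylsilyloxy)but-1-en-1-yl]zinc | CC[Si](CC)(CC)OC(C)(C)/C=C/[Zn]C | intermediate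
17 | (3E,5RS,6R,10E)-11-iodo-2,6,10-trimethyl-2-[(triethylsilyl)oxy]undeca-3,10-dien-5-ol | I/C=C(\C)CCC[C@@H](C)C(O)/C=C/C(C)(C)O[Si](CC)(CC)CC | intermediate
18 | 4-hydroxy-3-methylbenzaldehyde | Cc1cc(C=O)ccc1O | starting material
19 | 3-bromo-4-hydroxy-5-methylbenzaldehyde | Cc1cc(C=O)cc(Br)c1O | intermediate
20 | 3-bromo-4-methoxy-5-methylbenzaldehyde | COc1c(C)cc(C=O)cc1Br | intermediate
21 | 3-bromo-4-methoxy-5-methylphenyl formate | COc1c(C)cc(OC=O)cc1Br | intermediate
22 | 3-bromo-4-methoxy-5-methylphenol | COc1c(C)cc(O)cc1Br | intermediate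
23 | (3-bromo-4-methoxy-5-methylphenoxy)triisopropylsilane | COc1c(C)cc(O[Si](C(C)C)(C(C)C)C(C)C)cc1Br | intermediate
24 | but-3-yn-1-ol | C#CCCO | starting material
25 | (but-3-yn-1-yloxy)(tert-butyl)dimethylsilane | C#CCCO[Si](C)(C)C(C)(C)C | intermediate
26 | [(E)-4-(tert-butyldimethylsilyloxy)-2-methylbut-1-en-1-yl]dimethylalumane | C[Al](C)/C=C(\C)CCO[Si](C)(C)C(C)(C)C | intermediate
27 | lithium butyl[(E)-4-(tert-butyldimethylsilyloxy)-2-methylbut-1-en-1-yl]dimethylaluminate | [Li+].CCCC[Al-](C)(C)/C=C(\C)CCO[Si](C)(C)C(C)(C)C | intermediate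
28 | (E)-5-[(tert-butyldimethylsilyl)oxy]-3-methylpent-2-en-1-ol | OC/C=C(\C)CCO[Si](C)(C)C(C)(C)C | intermediate
29 | [(E)-(5-bromo-3-methylpent-3-en-1-yl)oxy](tert-butyl)dimethylsilane | BrC/C=C(\C)CCO[Si](C)(C)C(C)(C)C | intermediate
30 | {2-methoxy-3-methyl-5-[(triisopropylsilyl)oxy]phenyl}magnesium bromide | COc1c(C)cc(O[Si](C(C)C)(C(C)C)C(C)C)cc1[Mg]Br | intermediate
31 | tert-butyl{[(E)-5-{2-methoxy-3-methyl-5-[(triisopropylsilyl)oxy]phenyl}-3-methylpent-3-en-1-yl]oxy}dimethylsilane | COc1c(C)cc(O[Si](C(C)C)(C(C)C)C(C)C)cc1C/C=C(\C)CCO[Si](C)(C)C(C)(C)C | intermediate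
32 | (E)-5-{2-methoxy-3-methyl-5-[(triisopropylsilyl)oxy]phenyl}-3-methylpent-3-en-1-ol | COc1c(C)cc(O[Si](C(C)C)(C(C)C)C(C)C)cc1C/C=C(\C)CCO | intermediate
33 | (E)-5-{2-methoxy-3-methyl-5-[(triisopropylsilyl)oxy]phenyl}-3-methylpent-3-enal | COc1c(C)cc(O[Si](C(C)C)(C(C)C)C(C)C)cc1C/C=C(\C)CC=O | intermediate
34 | dichloro[(1E,6R,8E)-7-hydroxy-2,6,10-trimethyl-10-(triethylsilyloxy)undeca-1,8-dien-1-yl]chromium | Cl[Cr](Cl)/C=C(\C)CCC[C@@H](C)C(O)/C=C/C(C)(C)O[Si](CC)(CC)CC | intermediate
35 | (2E,5RS,6E,11R,12RS,13E)-1-{2-methoxy-3-methyl-5-[(triisopropylsilyl)oxy]phenyl}-3,7,11,15-tetramethyl-15-[(triethylsilyl)oxy]hexadeca-2,6,13-triene-5,12-diol | COc1c(C)cc(O[Si](C(C)C)(C(C)C)C(C)C)cc1C/C=C(\C)CC(O)/C=C(\C)CCC[C@@H](C)C(O)/C=C/C(C)(C)O[Si](CC)(CC)CC | intermediate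
36 | (2E,6E,11R,13E)-1-{2-methoxy-3-methyl-5-[(triisopropylsilyl)oxy]phenyl}-3,7,11,15-tetramethyl-15-[(triethylsilyl)oxy]hexadeca-2,6,13-triene-5,12-dione | COc1c(C)cc(O[Si](C(C)C)(C(C)C)C(C)C)cc1C/C=C(\C)CC(=O)/C=C(\C)CCC[C@@H](C)C(=O)/C=C/C(C)(C)O[Si](CC)(CC)CC | intermediate
37 | (2E,6E,11R,13E)-15-hydroxy-1-(5-hydroxy-2-methoxy-3-methylphenyl)-3,7,11,15-tetramethylhexadeca-2,6,13-triene-5,12-dione | COc1c(C)cc(O)cc1C/C=C(\C)CC(=O)/C=C(\C)CCC[C@@H](C)C(=O)/C=C/C(C)(C)O | target

**Totals and risks**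

Total step count: 23. Longest linear sequence: 12 steps (steps 1–8, 10, 21, 22, 23, from 2-methylpropane-1,3-diol).

The three steps most likely to fail:

Step 21 (coupling with the labile β,γ-unsaturated aldehyde). The fallback sets out from 32 and 17 and comes back at 36; it replaces the carbonyl addition by a base-free acylation, so the aldehyde is never a coupling partner. Alcohol 32 is oxidised through to the acid (DMP, then NaClO2/NaH2PO4/2-methylbut-2-ene) to give (E)-5-{2-methoxy-3-methyl-5-[(triisopropylsilyl)oxy]phenyl}-3-methylpent-3-enoic acid F5. This is condensed with thiophenol (DCC, DMAP cat., CH2Cl2, 0 °C) to S-phenyl (E)-5-{2-methoxy-3-methyl-5-[(triisopropylsilyl)oxy]phenyl}-3-methylpent-3-enethioate F6. Iodide 17 is stannylated (Me3SnSnMe3, Pd(PPh3)4 cat., toluene, 80 °C) to (3E,5RS,6R,10E)-2,6,10-trimethyl-2-[(triethylsilyl)oxy]-11-(trimethylstannyl)undeca-3,10-dien-5-ol F7. Liebeskind–Srogl coupling of the thioester and the stannane (Pd2(dba)3 cat., tri(2-furyl)phosphine, CuO2PPh2, THF, rt) gives (2E,6E,11R,12RS,13E)-12-hydroxy-1-{2-methoxy-3-methyl-5-[(triisopropylsilyl)oxy]phenyl}-3,7,11,15-tetramethyl-15-[(triethylsilyl)oxy]hexadeca-2,6,13-trien-5-one F8, and buffered DMP oxidation of the remaining carbinol gives 36.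

Step 1 (enantioselectivity of the desymmetrisation and acetyl migration in the monoacetate). The fallback sets out from 1 and comes back at 5; it uses the hydrolytic, enantiocomplementary mode of the same enzyme class on a diester that resists acyl migration, and functionalises the arms in the reverse order. Diol 1 is acylated (butyric anhydride, pyridine) to 2-methylpropane-1,3-diyl dibutanoate F1. Lipase-catalysed hydrolysis (Pseudomonas lipase, phosphate buffer pH 7, pH-stat) gives (R)-3-hydroxy-2-methylpropyl butanoate F2. Tosylation (TsCl, Et3N, DMAP cat.) gives (S)-2-methyl-3-(tosyloxy)propyl butanoate F3. Acid-catalysed methanolysis (AcCl cat., MeOH, rt) gives (S)-3-hydroxy-2-methylpropyl 4-methylbenzenesulfonate F4, and silylation (TBDPSCl, imidazole) gives 5.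

Step 23 (fluoride on a substrate with an epimerisable α-methyl ketone and a skipped enone). The fallback sets out from 35 and comes back at 37; it moves desilylation ahead of the oxidation, where no base-sensitive carbonyl exists, and ends with an enzymatic ester cleavage at neutral pH. Diol 35 is desilylated (TBAF, THF, rt) to (2E,6E,11R,13E)-1-(5-hydroxy-2-methoxy-3-methylphenyl)-3,7,11,15-tetramethylhexadeca-2,6,13-triene-5,12,15-triol F9. Phenol-selective acetylation (Ac2O 1.05 equiv, K2CO3, acetone, 0 °C) gives 3-[(2E,6E,11R,13E)-5,12,15-trihydroxy-3,7,11,15-tetramethylhexadeca-2,6,13-trien-1-yl]-4-methoxy-5-methylphenyl acetate F10. Buffered DMP oxidation of the two secondary carbinols gives 3-[(2E,6E,11R,13E)-15-hydroxy-3,7,11,15-tetramethyl-5,12-dioxohexadeca-2,6,13-trien-1-yl]-4-methoxy-5-methylphenyl acetate F11. A lipase (immobilised Candida antarctica lipase B, MTBE/phosphate buffer pH 7, 30 °C) then hydrolyses the aryl acetate to 37.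

**Further compounds**

F1 | step 1 | 2-methylpropane-1,3-diyl dibutanoate | CCCC(=O)OCC(C)COC(=O)CCC
F2 | step 1 | (R)-3-hydroxy-2-methylpropyl butanoate | OC[C@@H](C)COC(=O)CCC
F3 | step 1 | (S)-2-methyl-3-(tosyloxy)propyl butanoate | Cc1ccc(cc1)S(=O)(=O)OC[C@@H](C)COC(=O)CCC
F4 | step 1 | (S)-3-hydroxy-2-methylpropyl 4-methylbenzenesulfonate | Cc1ccc(cc1)S(=O)(=O)OC[C@@H](C)CO
F5 | step 21 | (E)-5-{2-methoxy-3-methyl-5-[(triisopropylsilyl)oxy]phenyl}-3-methylpent-3-enoic acid | COc1c(C)cc(O[Si](C(C)C)(C(C)C)C(C)C)cc1C/C=C(\C)CC(O)=O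
F6 | step 21 | S-phenyl (E)-5-{2-methoxy-3-methyl-5-[(triisopropylsilyl)oxy]phenyl}-3-methylpent-3-enethioate | COc1c(C)cc(O[Si](C(C)C)(C(C)C)C(C)C)cc1C/C=C(\C)CC(=O)Sc1ccccc1
F7 | step 21 | (3E,5RS,6R,10E)-2,6,10-trimethyl-2-[(triethylsilyl)oxy]-11-(trimethylstannyl)undeca-3,10-dien-5-ol | C[Sn](C)(C)/C=C(\C)CCC[C@@H](C)C(O)/C=C/C(C)(C)O[Si](CC)(CC)CC
F8 | step 21 | (2E,6E,11R,12RS,13E)-12-hydroxy-1-{2-methoxy-3-methyl-5-[(triisopropylsilyl)oxy]phenyl}-3,7,11,15-tetramethyl-15-[(triethylsilyl)oxy]hexadeca-2,6,13-trien-5-one | COc1c(C)cc(O[Si](C(C)C)(C(C)C)C(C)C)cc1C/C=C(\C)CC(=O)/C=C(\C)CCC[C@@H](C)C(O)/C=C/C(C)(C)O[Si](CC)(CC)CC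
F9 | step 23 | (2E,6E,11R,13E)-1-(5-hydroxy-2-methoxy-3-methylphenyl)-3,7,11,15-tetramethylhexadeca-2,6,13-triene-5,12,15-triol | COc1c(C)cc(O)cc1C/C=C(\C)CC(O)/C=C(\C)CCC[C@@H](C)C(O)/C=C/C(C)(C)O
F10 | step 23 | 3-[(2E,6E,11R,13E)-5,12,15-trihydroxy-3,7,11,15-tetramethylhexadeca-2,6,13-trien-1-yl]-4-methoxy-5-methylphenyl acetate | COc1c(C)cc(OC(C)=O)cc1C/C=C(\C)CC(O)/C=C(\C)CCC[C@@H](C)C(O)/C=C/C(C)(C)O
F11 | step 23 | 3-[(2E,6E,11R,13E)-15-hydroxy-3,7,11,15-tetramethyl-5,12-dioxohexadeca-2,6,13-trien-1-yl]-4-methoxy-5-methylphenyl acetate | COc1c(C)cc(OC(C)=O)cc1C/C=C(\C)CC(=O)/C=C(\C)CCC[C@@H](C)C(=O)/C=C/C(C)(C)O
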